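## Analysis of the target

The target is 8-geranylaromadendrin, a flavanonol. Ring A is a 5,7-dihydroxylated benzene ring fused to the dihydropyran-4-one ring C (O1, C2, C3, C4, C4a, C8a); ring B is a 4-hydroxyphenyl group on C2; C3 carries a hydroxyl group and C8 an (E)-3,7-dimethylocta-2,6-dienyl (geranyl) chain. There are two stereocentres, C2 (R) and C3 (R). They are adjacent and trans, so the aryl and hydroxyl groups are both equatorial and H2 and H3 are anti.

The α-ketol (C3–OH beside C4=O) is base-sensitive: it can epimerise, open ring C by loss of O1 from C2, or be dehydrogenated to the flavonol. The geranyl chain is sensitive in three ways. Its inner double bond cyclises onto the neighbouring 7-hydroxyl in strong acid. Its two trisubstituted alkenes exclude hydrogenolysis, dihydroxylation and peracids. Its CH2 on C8 is both benzylic and allylic.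

Three things make the synthesis hard:
- the geranyl group must sit at C8 and not C6, so the three phloroglucinol oxygens must be told apart and the one flanked by geranyl must become O1;
- the trans C2/C3 pair must be made as one enantiomer;
- C4 must reach the ketone level with the geranyl chain already in place.

The strategy rests on one feature. O1–C8a–C4a–C4 is the heterodiene of an ortho-quinone methide of ring A, and C2–C3 with its trans aryl and oxygen substituents is the two-carbon unit of an E-configured styryl ester. Ring C is therefore a hetero-Diels–Alder adduct.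

## Retrosynthetic reasoning

**17 from 16.** The three phenolic O–H bonds are unmasked last. Acetal (MOM) ethers are chosen because they leave without hydrogenolysis and survive base, hydride, a weak chiral acid and a quinone oxidant. The forward step must cleave three aryl acetals without cyclising the geranyl chain onto the freed 7-hydroxyl.

**16 from 15 from 14.** The C4 carbonyl is traced back through the benzylic alcohol 15 to the methylene compound 14. The cycloaddition delivers C4 as CH2, and the donors O1, O5 and O7 make its axial C–H the most hydridic bond of ring C. A quinone hydride acceptor with hydrolytic trapping gives 15. A mild oxidant selective for benzylic alcohols then gives 16 and leaves the non-benzylic 3-hydroxyl alone. The forward reaction must distinguish C4–H from the geranyl CH2 on C8.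

**14 from 13.** The C3–O ester bond is cleaved on the flavan, before C4 becomes a ketone. At that stage neither C2 nor C3 is acidic, so base is harmless. On an α-acyloxy ketone the same base would endanger both stereocentres.

**13 from 6 and 11 through 12.** O1–C2 and C3–C4 are cut together. They are the only ring C bonds not tied into the substitution pattern of ring A. Cutting both splits the molecule into an A-ring and a B-ring fragment of similar size, removes both stereocentres and turns the trans relationship into alkene geometry. The forward reaction has three tasks: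
- ionise 6 to methide 12 under conditions that spare the MOM ethers and the geranyl chain;
- orient 11 so that C4 bonds to the acetoxy-bearing carbon;
- select one face of the alkene.

**6 from 5 from 4.** The C4a–C4 bond is made by formylation ortho to the only free hydroxyl of 4, then reduction. Because that hydroxyl is the one flanked by geranyl, the ring oxygen ends up beside C8 and the regiochemistry is fixed.

**4 from 2 and 3; 2 from 1.** The C8–C1'' bond comes from ortho C-alkylation of the phenoxide of 2 with 3. Both ortho positions of 2 are equivalent, so only the ortho/para choice matters. 2 comes from 1 by two acetal O–C bonds.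

**11 from 10 from 9 from 8 from 7.** The E geometry of 11 encodes the trans relationship, so it must be made stereospecifically. The enol C–O bond is cut to an E-alkenylboron compound (10, from 9) for a stereoretentive copper coupling. Enol acylation of the arylacetaldehyde would give E/Z mixtures. The C=C bond of 9 comes from aldehyde 8 by a boron–Wittig olefination, and 8 from 7.

## Alternatives that were turned down

**Alternative 1:** The C2–C3 bond is disconnected by a reverse acyloin shift. Ring C contracts to the dihydrobenzofuranol A2, in which C2 is bonded to a carbinol carbon (the future C4) that also carries a formyl group (the future C3).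

- Forward key step: a Lewis-acidic aluminium alkoxide chelates the hydroxyl and formyl oxygens of A2. C2 shifts with retention to the formyl carbon, the carbinol carbon becomes the aryl ketone, and the five-membered ring expands to the silyl-protected flavanonol A1.
- For: the C4 ketone and C3 hydroxyl arrive at the final oxidation level, so nothing has to be oxidised beside the geranyl CH2. On this point it is stronger than the chosen route. Its silyl ethers leave with fluoride, which is gentler to the geranyl chain than acid. The shift is driven by turning an aldehyde into a conjugated aryl ketone.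
- Against: A2 carries a fully substituted carbinol centre next to C2, and both must be set before the key step. The obvious precursors pass through a 2-aryl benzofuranone whose C2 is α to a ketone and benzylic, hence configurationally labile. The electron-rich ring A carbon is also a good migrating group; its shift would put the carbonyl at C3. α-Hydroxy aldehydes also fragment readily.
- Comparison: the chosen route offers a shorter, convergent assembly in which ring C and both stereocentres form in one step from two achiral fragments, each four steps from commodity materials.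

**Alternative 2:** Ring A is disconnected at C8–C8a and C4a–C5, leaving the chiral dihydropyranone A4 (ring C with both stereocentres) and the geranyl acetoacetate A5.

- Forward key step: the dianion of A5 attacks C8a of A4 through its γ carbon and displaces the methylsulfanyl group. The derived extended enolate closes from C4a onto the ester carbon, and tautomerisation gives the aromatic ring of A3.
- For: the geranyl group is on C8 by construction, because the carbon that bears it is the one bonded to C8a. This is stronger than the chosen route, which must differentiate the phloroglucinol oxygens. Ring A needs no protecting groups and C4 is already a ketone.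
- Against: the annulation runs with several equivalents of strong base on a substrate whose C3–H is α to the ketone. Enolisation there allows epimerisation and expulsion of O1 from C2 (O1 is a vinylogous carboxylate leaving group), which would destroy both stereocentres. The dianion can also add to the ketone. A4 itself needs an enantioselective synthesis of a trans 2-aryl-3-alkoxy pyranone.
- Comparison: the chosen route sets the stereocentres under weak acid at or below room temperature and never exposes them to strong base.

**Alternative 3:** Ring C is disconnected at O1–C8a and C4a–C4, leaving the silyl aryl triflate A7 as aryne precursor and the anti hydroxy ester A8.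

- Forward key step: fluoride generates the aryne across C4a–C8a. The benzylic alkoxide of A8 adds at C8a and the aryl anion at C4a acylates the ester, giving A6.
- For: both stereocentres are made beforehand in an acyclic ester by established asymmetric chemistry, away from the geranyl chain. This is stronger than the chosen route, whose enantiocontrol is new. C4 arrives as the ketone, and the 5-alkoxy group polarises the aryne towards attack at C8a.
- Against: C8a is flanked by the geranyl chain, so the electronically preferred site is the hindered one. The adjacent geranyl alkene can trap the aryne. The β-alkoxide of A8 can undergo retro-aldol cleavage or α-epimerisation. The anti ester needs an inversion after a syn-selective dihydroxylation, or an anti-selective glycolate aldol. A7 would be made from phenol 4, so it inherits the phloroglucinol differentiation and adds ortho-silylation and triflation steps.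
- Comparison: the chosen route is shorter and uses the same phenol 4 directly.

Key step: step 9

Geranyl means (2E)-3,7-dimethylocta-2,6-dien-1-yl throughout.

Assumption: which antipode of the chiral phosphoric acid leads to the (2R,3S) adduct cannot be derived from structure alone; the route is written for the one that does.

## Route

Step 1
Reactants: 1 phloroglucinol (benzene-1,3,5-triol)
Product: 2 3,5-bis(methoxymethoxy)phenol
Conditions: MOMCl (2.0 equiv), i-Pr2NEt (2.4 equiv), THF, 0 °C → rt
Reagents that add atoms: chloromethyl methyl ether, COCCl
Why: Base-mediated O-alkylation of phenols to acetal ethers; the three hydroxyls are equivalent, so two equivalents of reagent should give the bis-ether as the main component of a statistical mixture, with the mono- and tris-ethers separated and recycled.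

Step 2
Reactants: 2 3,5-bis(methoxymethoxy)phenol; 3 geranyl bromide
Product: 4 2-geranyl-3,5-bis(methoxymethoxy)phenol
Conditions: NaH (1.0 equiv), toluene, 0 °C → rt; then 3 (0.8 equiv), rt
Reagents that add atoms: none
Why: Ortho C-alkylation of a sodium phenoxide in a non-polar solvent: the tight ion pair delivers the allylic bromide to the ortho carbon through a cyclic SN2 transition state, so C-alkylation should outrun O-alkylation and the E geometry of 3 is kept. Both ortho positions of 2 are equivalent and lead to 4; the para position lies between two MOM-oxy groups and away from the sodium ion.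

Step 3
Reactants: 4 2-geranyl-3,5-bis(methoxymethoxy)phenol
Product: 5 3-geranyl-2-hydroxy-4,6-bis(methoxymethoxy)benzaldehyde
Conditions: MgCl2, Et3N, (CH2O)n, MeCN, reflux
Reagents that add atoms: paraformaldehyde (as formaldehyde), C=O
Why: Casnati–Skattebøl ortho-formylation: the magnesium phenoxide delivers formaldehyde to the ortho carbon and a second formaldehyde oxidises the resulting alkoxide by hydride transfer. Only one ortho position is free, this manifold does not formylate para, and MOM ethers and alkenes tolerate the basic medium.

Step 4
Reactants: 5 3-geranyl-2-hydroxy-4,6-bis(methoxymethoxy)benzaldehyde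
Product: 6 2-geranyl-6-(hydroxymethyl)-3,5-bis(methoxymethoxy)phenol
Conditions: NaBH4, THF/MeOH, 0 °C; pH 7 buffer work-up
Reagents that add atoms: none
Why: Hydride reduction of an aldehyde; low temperature and a buffered work-up should keep the electron-rich salicyl alcohol from ionising to the methide, and the product is used without chromatography on acidic silica.

Step 5
Reactants: 7 4-hydroxybenzaldehyde
Product: 8 4-(methoxymethoxy)benzaldehyde
Conditions: MOMCl, i-Pr2NEt, CH2Cl2, 0 °C → rt
Reagents that add atoms: chloromethyl methyl ether, COCCl
Why: O-alkylation of a phenol to its MOM ether; this acetal keeps ring B a strong donor for the key step and leaves in the same final operation as the ring A ethers.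

Step 6
Reactants: 8 4-(methoxymethoxy)benzaldehyde
Product: 9 2-[(E)-2-[4-(methoxymethoxy)phenyl]ethenyl]-4,4,5,5-tetramethyl-1,3,2-dioxaborolane
Conditions: CH2(Bpin)2, lithium 2,2,6,6-tetramethylpiperidide, THF, 0 °C; then 8, −78 °C → rt
Reagents that add atoms: bis[(pinacolato)boryl]methane, CC1(C)OB(CB2OC(C)(C)C(C)(C)O2)OC1(C)C
Why: Boron–Wittig olefination: the lithiated geminal bis(boronate) adds to the aldehyde and eliminates a boryloxide, which with aromatic aldehydes should give the trans alkenylboronate with high E selectivity.

Step 7
Reactants: 9 2-[(E)-2-[4-(methoxymethoxy)phenyl]ethenyl]-4,4,5,5-tetramethyl-1,3,2-dioxaborolane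
Product: 10 potassium (E)-trifluoro{2-[4-(methoxymethoxy)phenyl]ethenyl}borate
Conditions: KHF2 (aq.), MeOH, rt
Reagents that add atoms: potassium hydrogen difluoride, [K+].F[H-]F
Why: Standard conversion of a pinacol boronate into the crystalline trifluoroborate salt; the alkene geometry is untouched and the aryl MOM ether should withstand the weakly acidic fluoride medium at room temperature.

Step 8
Reactants: 10 potassium (E)-trifluoro{2-[4-(methoxymethoxy)phenyl]ethenyl}borate
Product: 11 (E)-2-[4-(methoxymethoxy)phenyl]ethenyl acetate
Conditions: AcOH, CuBr (10 mol %), DMAP (20 mol %), 4 Å MS, O2 (1 atm), CH2Cl2, 40 °C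
Reagents that add atoms: acetic acid, CC(=O)O
Why: Copper-catalysed oxidative (Chan–Lam-type) C–O coupling of an alkenyltrifluoroborate with a carboxylic acid; transmetalation and reductive elimination proceed with retention, so the E geometry of 10 should be carried into the enol ester.

Step 9
Reactants: 6 2-geranyl-6-(hydroxymethyl)-3,5-bis(methoxymethoxy)phenol; 11 (E)-2-[4-(methoxymethoxy)phenyl]ethenyl acetate
Product: 13 (2R,3S)-8-geranyl-5,7,4'-tris(methoxymethoxy)flavan-3-yl acetate, via ortho-quinone methide 12 (not isolated)
Conditions: TRIP [3,3'-bis(2,4,6-triisopropylphenyl)-1,1'-binaphthyl-2,2'-diyl hydrogen phosphate] (10 mol %, the enantiomer that gives (2R,3S)-13), 5 Å MS, toluene, 0 °C → rt; 11 (2 equiv), 6 added slowly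
Reagents that add atoms: none
Why: Proposed new method: the phosphoric acid protonates the benzylic hydroxyl of 6, water leaves with help from the ortho and para MOM-oxy donors, and methide 12 stays hydrogen-bonded or ion-paired to the chiral phosphate; its CH2 terminus (C4) then bonds to the acetoxy-bearing carbon of 11 while the methide oxygen (O1) bonds to the benzylic carbon in a concerted but strongly asynchronous inverse-demand hetero-[4+2]. The closest known reaction type is the acid-catalysed [4+2] of in situ generated ortho-quinone methides with electron-rich styrenes and enol ethers to chromans, made enantioselective by chiral phosphoric acids for substituted methides; an unsubstituted methide paired with a styryl ester has not been shown. Ring C closes in the six-membered pericyclic transition state itself, with O1–C2 and C4–C3 formed suprafacially on both partners, and not by a separate cyclisation. The trans relationship of C2 and C3 is set by the E geometry of 11, which suprafacial addition preserves. Their absolute configuration is set by which face of 11 can reach the catalyst-bound methide inside the pocket of the 3,3'-aryl groups. Regioselectivity requires positive charge to build at C2, and the 4-alkoxyphenyl group secures this because a para-alkoxybenzyl cation is far better stabilised than an acyloxy carbenium ion. Chemoselectivity over the geranyl alkenes should follow from the higher nucleophilicity of the conjugated styrene, supported by excess 11 and slow addition of 6; the MOM ethers and the geranyl chain should tolerate this weak acid.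

Step 10
Reactants: 13 (2R,3S)-8-geranyl-5,7,4'-tris(methoxymethoxy)flavan-3-yl acetate
Product: 14 (2R,3S)-8-geranyl-5,7,4'-tris(methoxymethoxy)flavan-3-ol
Conditions: K2CO3 (cat.), MeOH, rt
Reagents that add atoms: none
Why: Base-catalysed transesterification (Zemplén-type) of a secondary acetate; on the flavan neither C2 nor C3 is acidic, so the ester is removed here and not after C4 has become a ketone.

Step 11
Reactants: 14 (2R,3S)-8-geranyl-5,7,4'-tris(methoxymethoxy)flavan-3-ol
Product: 15 (2R,3S)-8-geranyl-5,7,4'-tris(methoxymethoxy)flavan-3,4-diol (C4 epimers)
Conditions: DDQ (1.1 equiv), CH2Cl2/H2O (10:1), 0 °C → rt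
Reagents that add atoms: water, O
Why: Quinone-mediated benzylic hydride abstraction at C4 with capture of the cation by water, the reaction type used to functionalise C4 of 5,7-dialkoxyflavan-3-ols. The axial C4–H is held parallel to the π system of ring A and is activated by O1, O5 and O7, whereas the geranyl CH2 on C8 lies between two ortho oxygens that hold both its C–H bonds near the ring plane. C2 and C3 are not touched and the C4 configuration is irrelevant.

Step 12
Reactants: 15 (2R,3S)-8-geranyl-5,7,4'-tris(methoxymethoxy)flavan-3,4-diol
Product: 16 (2R,3R)-8-geranyl-3-hydroxy-5,7,4'-tris(methoxymethoxy)flavanone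
Conditions: MnO2 (activated, excess), CH2Cl2, rt
Reagents that add atoms: none
Why: MnO2 oxidises benzylic alcohols selectively, so the 4-hydroxyl should become the ketone while the non-benzylic 3-hydroxyl is kept and the 3,4-dione is avoided. The C3 descriptor changes from S to R only because C4 gains priority.

Step 13
Reactants: 16 (2R,3R)-8-geranyl-3-hydroxy-5,7,4'-tris(methoxymethoxy)flavanone
Product: 17 (2R,3R)-8-geranyl-3,5,7-trihydroxy-2-(4-hydroxyphenyl)chroman-4-one (8-geranylaromadendrin)
Conditions: 3 M aq. HCl/MeOH (1:4), 40 °C
Reagents that add atoms: none
Why: Acid-catalysed acetal exchange removes the three aryl MOM ethers; trans flavanonols are configurationally stable in acid, and mild temperature and short exposure should avoid cyclisation of the 7-hydroxyl onto the geranyl double bond.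

## Compound list

1 | phloroglucinol (benzene-1,3,5-triol) | Oc1cc(O)cc(O)c1 | starting material
2 | 3,5-bis(methoxymethoxy)phenol | COCOc1cc(O)cc(OCOC)c1 | intermediate
3 | geranyl bromide, (2E)-1-bromo-3,7-dimethylocta-2,6-diene | CC(C)=CCC/C(C)=C/CBr | starting material
4 | 2-geranyl-3,5-bis(methoxymethoxy)phenol | CC(C)=CCC/C(C)=C/Cc1c(OCOC)cc(OCOC)cc1O | intermediate
5 | 3-geranyl-2-hydroxy-4,6-bis(methoxymethoxy)benzaldehyde | CC(C)=CCC/C(C)=C/Cc1c(OCOC)cc(OCOC)c(C=O)c1O | intermediate
6 | 2-geranyl-6-(hydroxymethyl)-3,5-bis(methoxymethoxy)phenol | CC(C)=CCC/C(C)=C/Cc1c(OCOC)cc(OCOC)c(CO)c1O | intermediate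
7 | 4-hydroxybenzaldehyde | O=Cc1ccc(O)cc1 | starting material
8 | 4-(methoxymethoxy)benzaldehyde | COCOc1ccc(C=O)cc1 | intermediate
9 | 2-[(E)-2-[4-(methoxymethoxy)phenyl]ethenyl]-4,4,5,5-tetramethyl-1,3,2-dioxaborolane | COCOc1ccc(/C=C/B2OC(C)(C)C(C)(C)O2)cc1 | intermediate
10 | potassium (E)-trifluoro{2-[4-(methoxymethoxy)phenyl]ethenyl}borate | COCOc1ccc(/C=C/[B-](F)(F)F)cc1.[K+] | intermediate
11 | (E)-2-[4-(methoxymethoxy)phenyl]ethenyl acetate | CC(=O)O/C=C/c1ccc(OCOC)cc1 | intermediate
12 | 2-geranyl-3,5-bis(methoxymethoxy)-6-methylidenecyclohexa-2,4-dien-1-one | CC(C)=CCC/C(C)=C/CC1=C(OCOC)C=C(OCOC)C(=C)C1=O | intermediate (not isolated)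
13 | (2R,3S)-8-geranyl-5,7,4'-tris(methoxymethoxy)flavan-3-yl acetate | CC(C)=CCC/C(C)=C/Cc1c(OCOC)cc(OCOC)c2c1O[C@H](c1ccc(OCOC)cc1)[C@@H](OC(C)=O)C2 | intermediate
14 | (2R,3S)-8-geranyl-5,7,4'-tris(methoxymethoxy)flavan-3-ol | CC(C)=CCC/C(C)=C/Cc1c(OCOC)cc(OCOC)c2c1O[C@H](c1ccc(OCOC)cc1)[C@@H](O)C2 | intermediate
15 | (2R,3S)-8-geranyl-5,7,4'-tris(methoxymethoxy)flavan-3,4-diol, C4 epimers | CC(C)=CCC/C(C)=C/Cc1c(OCOC)cc(OCOC)c2c1O[C@H](c1ccc(OCOC)cc1)[C@@H](O)C2O | intermediate
16 | (2R,3R)-8-geranyl-3-hydroxy-5,7,4'-tris(methoxymethoxy)flavanone | CC(C)=CCC/C(C)=C/Cc1c(OCOC)cc(OCOC)c2c1O[C@H](c1ccc(OCOC)cc1)[C@@H](O)C2=O | intermediate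
17 | (2R,3R)-8-geranyl-3,5,7-trihydroxy-2-(4-hydroxyphenyl)chroman-4-one | CC(C)=CCC/C(C)=C/Cc1c(O)cc(O)c2c1O[C@H](c1ccc(O)cc1)[C@@H](O)C2=O | target

## Step count and least certain steps

Total step count: 13. Longest linear sequence: 9 steps (steps 1–4, then 9–13; the branch 5–8, then 9–13, is equally long).

**Step 9 (key step).** Most likely to go wrong:
- poor facial discrimination, because 11 has no hydrogen-bond donor to anchor it to the phosphate, so the sense and level of induction rest on the catalyst pocket alone;
- loss of regiocontrol if the acyloxy group competes as donor;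
- self-condensation of the methide with its own precursor;
- loss of stereospecificity if the addition becomes stepwise and the benzylic cation rotates before ring closure.

Fallback (known chemistry, from 5 and 8 to 17): the free phenol of 5 is capped with MOMCl and i-Pr2NEt to give 3-geranyl-2,4,6-tris(methoxymethoxy)benzaldehyde F1. MeMgBr addition gives racemic 1-[3-geranyl-2,4,6-tris(methoxymethoxy)phenyl]ethanol F2. Dess–Martin periodinane gives 1-[3-geranyl-2,4,6-tris(methoxymethoxy)phenyl]ethanone F3. Claisen–Schmidt condensation with 8 (KOH, EtOH) gives the (E)-chalcone F4. Juliá–Colonna epoxidation (poly-L-leucine, urea–H2O2, DBU, THF) attacks only the enone and gives the (αR,βS)-epoxy ketone F5. HCl in MeOH removes the four MOM groups, and the freed 2'-hydroxyl opens the epoxide at the benzylic carbon with inversion, giving 17 directly.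

**Step 11.** Most likely to go wrong: competing hydride abstraction from the benzylic–allylic CH2 of the geranyl chain, or further oxidation by the quinone, because both positions sit on the same electron-rich ring.

Fallback (from 5 and 11 to 15), which carries the C4 oxygen in from the aldehyde so that no C–H oxidation is needed: 5 is converted with trimethyl orthoformate and catalytic acid into 2-(dimethoxymethyl)-6-geranyl-3,5-bis(methoxymethoxy)phenol F6. Under the chiral phosphoric acid (enantiomer as required for F7), F6 loses methanol to the α-methoxy methide, which adds 11 to give (2R,3S)-8-geranyl-4-methoxy-5,7,4'-tris(methoxymethoxy)flavan-3-yl acetate F7; its enantioselectivity would have to be established anew. K2CO3 in MeOH gives (2R,3S)-8-geranyl-4-methoxy-5,7,4'-tris(methoxymethoxy)flavan-3-ol F8. Exchange of the benzylic methoxy group for hydroxyl (pyridinium tosylate, wet MeCN) gives 15.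

**Step 2.** Most likely to go wrong: O-alkylation, para-alkylation or double alkylation of the phenoxide, lowering the yield of the ortho product.

Fallback (from 1 and 3 to 4): excess 1 is C-alkylated with 3 (DBU, THF) to give 2-geranylbenzene-1,3,5-triol F9, a single isomer by symmetry. Two equivalents of MOMCl with i-Pr2NEt then protect the unhindered 5-hydroxyl and one of the two equivalent flanking hydroxyls, giving 4.

**Step 4.** Most likely to go wrong: over-reduction, in which the salicyl alkoxide ionises to the methide and takes up a second hydride, or oligomerisation of the labile alcohol on isolation.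

Fallback (from 4 to 6, bypassing the aldehyde): 4 is heated with PhB(OH)2, paraformaldehyde and catalytic propionic acid in toluene to give 8-geranyl-5,7-bis(methoxymethoxy)-2-phenyl-4H-1,3,2-benzodioxaborinine F10, a stable, storable form of the salicyl alcohol. Transesterification with propane-1,3-diol releases 6 just before use.

**Step 8.** Most likely to go wrong: protodeboronation or homocoupling of the alkenylboron species, or slow coupling with the small carboxylic acid.

Fallback (from 9 to 11): 9 is oxidised with NaBO3·4H2O to [4-(methoxymethoxy)phenyl]acetaldehyde F11, which is enol-acetylated (Ac2O, KOAc) to 11 together with (Z)-2-[4-(methoxymethoxy)phenyl]ethenyl acetate F12. 11 is separated on AgNO3-impregnated silica and F12 is recycled by iodine-catalysed equilibration.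

## Further compounds

F1 | step 9 | 3-geranyl-2,4,6-tris(methoxymethoxy)benzaldehyde | CC(C)=CCC/C(C)=C/Cc1c(OCOC)cc(OCOC)c(C=O)c1OCOC
F2 | step 9 | 1-[3-geranyl-2,4,6-tris(methoxymethoxy)phenyl]ethanol (racemic) | CC(C)=CCC/C(C)=C/Cc1c(OCOC)cc(OCOC)c(C(C)O)c1OCOC
F3 | step 9 | 1-[3-geranyl-2,4,6-tris(methoxymethoxy)phenyl]ethanone | CC(C)=CCC/C(C)=C/Cc1c(OCOC)cc(OCOC)c(C(C)=O)c1OCOC
F4 | step 9 | (E)-1-[3-geranyl-2,4,6-tris(methoxymethoxy)phenyl]-3-[4-(methoxymethoxy)phenyl]prop-2-en-1-one | CC(C)=CCC/C(C)=C/Cc1c(OCOC)cc(OCOC)c(C(=O)/C=C/c2ccc(OCOC)cc2)c1OCOC
F5 | step 9 | [3-geranyl-2,4,6-tris(methoxymethoxy)phenyl]{(2R,3S)-3-[4-(methoxymethoxy)phenyl]oxiran-2-yl}methanone | CC(C)=CCC/C(C)=C/Cc1c(OCOC)cc(OCOC)c(C(=O)[C@@H]2O[C@H]2c2ccc(OCOC)cc2)c1OCOC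
F6 | step 11 | 2-(dimethoxymethyl)-6-geranyl-3,5-bis(methoxymethoxy)phenol | CC(C)=CCC/C(C)=C/Cc1c(OCOC)cc(OCOC)c(C(OC)OC)c1O
F7 | step 11 | (2R,3S)-8-geranyl-4-methoxy-5,7,4'-tris(methoxymethoxy)flavan-3-yl acetate, C4 epimers | CC(C)=CCC/C(C)=C/Cc1c(OCOC)cc(OCOC)c2c1O[C@H](c1ccc(OCOC)cc1)[C@@H](OC(C)=O)C2OC
F8 | step 11 | (2R,3S)-8-geranyl-4-methoxy-5,7,4'-tris(methoxymethoxy)flavan-3-ol, C4 epimers | CC(C)=CCC/C(C)=C/Cc1c(OCOC)cc(OCOC)c2c1O[C@H](c1ccc(OCOC)cc1)[C@@H](O)C2OC
F9 | step 2 | 2-geranylbenzene-1,3,5-triol | CC(C)=CCC/C(C)=C/Cc1c(O)cc(O)cc1O
F10 | step 4 | 8-geranyl-5,7-bis(methoxymethoxy)-2-phenyl-4H-1,3,2-benzodioxaborinine | CC(C)=CCC/C(C)=C/Cc1c(OCOC)cc(OCOC)c2c1OB(c1ccccc1)OC2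
F11 | step 8 | [4-(methoxymethoxy)phenyl]acetaldehyde | COCOc1ccc(CC=O)cc1
F12 | step 8 | (Z)-2-[4-(methoxymethoxy)phenyl]ethenyl acetate | CC(=O)O/C=C\c1ccc(OCOC)cc1
A1 | alternative 1 | (2R,3R)-8-geranyl-3-hydroxy-5,7,4'-tris(tert-butyldimethylsilyloxy)flavanone | CC(C)=CCC/C(C)=C/Cc1c(O[Si](C)(C)C(C)(C)C)cc(O[Si](C)(C)C(C)(C)C)c2c1O[C@H](c1ccc(O[Si](C)(C)C(C)(C)C)cc1)[C@@H](O)C2=O
A2 | alternative 1 | (2R,3S)-7-geranyl-3-hydroxy-4,6-bis(tert-butyldimethylsilyloxy)-2-[4-(tert-butyldimethylsilyloxy)phenyl]-2,3-dihydro-1-benzofuran-3-carbaldehyde (C3 configuration as a chelated shift would require) | CC(C)=CCC/C(C)=C/Cc1c(O[Si](C)(C)C(C)(C)C)cc(O[Si](C)(C)C(C)(C)C)c2c1O[C@H](c1ccc(O[Si](C)(C)C(C)(C)C)cc1)[C@]2(O)C=O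
A3 | alternative 2 | (2R,3R)-8-geranyl-5,7-dihydroxy-3,4'-bis(methoxymethoxy)flavanone | CC(C)=CCC/C(C)=C/Cc1c(O)cc(O)c2c1O[C@H](c1ccc(OCOC)cc1)[C@@H](OCOC)C2=O
A4 | alternative 2 | (2R,3R)-3-(methoxymethoxy)-2-[4-(methoxymethoxy)phenyl]-6-(methylsulfanyl)-2,3-dihydro-4H-pyran-4-one | O1[C@H](c2ccc(OCOC)cc2)[C@@H](OCOC)C(=O)C=C1SC
A5 | alternative 2 | methyl (6E)-7,11-dimethyl-3-oxododeca-6,10-dienoate (methyl 4-geranylacetoacetate) | CC(C)=CCC/C(C)=C/CCC(=O)CC(=O)OC
A6 | alternative 3 | (2R,3R)-8-geranyl-3,5,7,4'-tetrakis(methoxymethoxy)flavanone | CC(C)=CCC/C(C)=C/Cc1c(OCOC)cc(OCOC)c2c1O[C@H](c1ccc(OCOC)cc1)[C@@H](OCOC)C2=O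
A7 | alternative 3 | 2-geranyl-3,5-bis(methoxymethoxy)-6-(trimethylsilyl)phenyl trifluoromethanesulfonate | CC(C)=CCC/C(C)=C/Cc1c(OCOC)cc(OCOC)c([Si](C)(C)C)c1OS(=O)(=O)C(F)(F)F
A8 | alternative 3 | methyl (2R,3R)-3-hydroxy-2-(methoxymethoxy)-3-[4-(methoxymethoxy)phenyl]propanoate | O[C@H](c1ccc(OCOC)cc1)[C@@H](OCOC)C(=O)OC
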